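**Retrosynthetic overview**
1. Target 20 comes from its 15-O-TBS ether 19. Cutting C6–C7 opens the ten-membered ring and the lactone together and leads to the acyclic aldehyde/2-(methoxycarbonyl)allylboronate 17. In 17 the acrylate β-carbon C7 acts as a donor (homoenolate equivalent) toward the C6 aldehyde.
2. The allylboronate comes from ynoate 14 by syn-hydroalumination and trapping with ICH2Bpin. C7–C8 comes from methyl propiolate and aldehyde 10, and the angelate is put on by Mitsunobu inversion.
3. C9–C10 comes from catalytic asymmetric allylboration of the methyl ketone of Z-ene-dione 7. The enone and the carbinol are then stored together as a 2-methoxy-2,5-dihydrofuran.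
4. The Z-ene-dione comes from furan 6. C3–C4 comes from 2-methylfuran, used as a masked (Z)-4-oxopent-2-enoyl anion, adding to enal 3 under iminium catalysis.
5. Ring order: a temporary dihydrofuran is made in step 4 and opened in step 9. The ten-membered carbocycle and then the γ-lactone both form in step 10.

Atom labels (germacrane): C1=C2 alkene, C3 ketone, C4 CH bearing C15H2OH, C6 lactone O–CH, C7 ring fusion, C8 angelate carbon, C10 carbinol (C14 methyl), C11–C13 methylene lactone.

Assumption: the target is treated as the open Z-γ-hydroxy enone drawn (it may equilibrate with its 3,10-hemiketal), and the absolute sense of the three chiral catalysts is taken from their model substrates, the antipode of each being commercial.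

**Step 1**
Reactants: 1 allyloxy(tert-butyl)dimethylsilane; 2 (E)-crotonaldehyde
Product: 3 (E)-4-(tert-butyldimethylsilyloxy)but-2-enal
Conditions: second-generation Hoveyda–Grubbs catalyst (2 mol %), 2 (5 equiv), CH2Cl2, 40 °C
Reagents that add atoms: none
Why: Olefin cross-metathesis between a reactive allyl ether and an electron-poor enal partner favours the cross product and gives the E-enal under thermodynamic control while propene escapes as a gas.

**Step 2**
Reactants: 3 (E)-4-(tert-butyldimethylsilyloxy)but-2-enal; 4 2-methylfuran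
Product: 6 (S)-tert-butyl[4,4-dimethoxy-2-(5-methylfuran-2-yl)butoxy]dimethylsilane, via furyl aldehyde 5 (not isolated)
Conditions: (2S,5S)-5-benzyl-2-tert-butyl-3-methylimidazolidin-4-one·CF3CO2H (20 mol %), 4 (3 equiv), EtOAc, −40 °C; then HC(OMe)3, MeOH, PPTS (5 mol %), 0 °C
Reagents that add atoms: trimethyl orthoformate COC(OC)OC
Why: In this iminium-catalysed asymmetric Friedel–Crafts conjugate addition, C5 of 2-methylfuran (the future C3 ketone carbon) serves as a masked (Z)-4-oxopent-2-enoyl anion and bonds to the electrophilic β-carbon of the enal (a formal asymmetric Stetter reaction), the benzyl and tert-butyl groups of the catalyst leave one face of the E-iminium ion open so that C4 is set as S, and the aldehyde is then masked in the same flask by acid-catalysed acetalisation.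

**Step 3**
Reactants: 6 (S)-furyl dimethyl acetal
Product: 7 (S,Z)-6-[(tert-butyldimethylsilyloxy)methyl]-8,8-dimethoxyoct-3-ene-2,5-dione
Conditions: mCPBA (1.05 equiv), CH2Cl2, 0 °C, dark; aq NaHCO3 wash, used crude
Reagents that add atoms: mCPBA OOC(=O)c1cccc(Cl)c1
Why: Oxidative furan ring opening (epoxidation of the electron-rich 2,5-dialkylfuran followed by ring opening) gives the ene-dione, whose Z geometry is inherited from the ring and becomes the Z-enone of the target, and C4 is not touched at 0 °C.

**Step 4**
Reactants: 7 Z-ene-dione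
Product: 9 (5R)-2-[(2S)-1-(tert-butyldimethylsilyloxy)-4,4-dimethoxybutan-2-yl]-2-methoxy-5-methyl-5-(prop-2-enyl)-2,5-dihydrofuran (both anomers at the ketal carbon), via tertiary carbinol 8 (not isolated)
Conditions: CH2=CHCH2B(OiPr)2 (1.5 equiv), (R)-3,3'-Br2-BINOL (15 mol %), PhCF3/toluene 3:1, −35 °C; then MeOH, PPTS (10 mol %), rt
Reagents that add atoms: diisopropyl allylboronate C=CCB(OC(C)C)OC(C)C; methanol CO
Why: Chiral-diol-catalysed asymmetric allylboration of a ketone through a closed chair transition state attacks the unhindered methyl ketone rather than the α-branched C3 ketone, tells CH3 from the alkenyl group so that Re-face attack sets C10 as R, and the Z geometry then lets the new oxygen close onto C3 so that MeOH/PPTS stores enone and carbinol together as a methyl ketal.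

**Step 5**
Reactants: 9 allyl dihydrofuran ketal
Product: 10 2-[(2R)-5-[(2S)-1-(tert-butyldimethylsilyloxy)-4,4-dimethoxybutan-2-yl]-5-methoxy-2-methyl-2,5-dihydrofuran-2-yl]acetaldehyde
Conditions: OsO4 (2 mol %), NaIO4 (4 equiv), 2,6-lutidine (2 equiv), dioxane/H2O 3:1, rt
Reagents that add atoms: sodium periodate [Na+].[O-]I(=O)(=O)=O
Why: In the Lemieux–Johnson cleavage OsO4 dihydroxylates the unhindered monosubstituted alkene much faster than the ring alkene flanked by two fully substituted oxygen-bearing carbons, periodate cleaves the diol, lutidine keeps the medium neutral for ketal, acetal and silyl ether, and no stereocentre is touched.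

**Step 6**
Reactants: 10 C8 aldehyde; 11 methyl propiolate
Product: 12 methyl (4S)-4-hydroxy-5-[(2R)-5-[(2S)-1-(tert-butyldimethylsilyloxy)-4,4-dimethoxybutan-2-yl]-5-methoxy-2-methyl-2,5-dihydrofuran-2-yl]pent-2-ynoate
Conditions: 11 (4 equiv), ZnEt2 (4 equiv), (R)-BINOL (40 mol %), HMPA (2 equiv), CH2Cl2, rt, 16 h; Ti(OiPr)4 (1 equiv), 1 h; then 10, rt; aq NH4Cl
Reagents that add atoms: none
Why: BINOL–titanium-catalysed asymmetric alkynylzinc addition to an aliphatic aldehyde is weakly basic enough for the β-alkoxy aldehyde, and (R)-BINOL directs Re-face attack to give the 8S carbinol, which is the epimer needed for the inversion in the next step.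

**Step 7**
Reactants: 12 (8S)-propargylic alcohol; 13 angelic acid
Product: 14 methyl (4R)-4-[(Z)-2-methylbut-2-enoyloxy]-5-[(2R)-5-[(2S)-1-(tert-butyldimethylsilyloxy)-4,4-dimethoxybutan-2-yl]-5-methoxy-2-methyl-2,5-dihydrofuran-2-yl]pent-2-ynoate
Conditions: PPh3 and DIAD (1.5 equiv each, premixed), 13 (1.5 equiv), toluene, −10 °C to rt
Reagents that add atoms: none
Why: Mitsunobu esterification proceeds by clean SN2 inversion at the unhindered propargylic carbon (a cation there is disfavoured by the electron-poor alkyne) and sets C8 as R, the acid is never activated as an acyl donor so the Z-angelate cannot isomerise to tiglate, and no amine base is present that could isomerise the γ-oxy ynoate.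

**Step 8**
Reactants: 14 angeloyloxy ynoate
Product: 16 methyl (2Z,4R)-4-(angeloyloxy)-5-[(2R)-dihydrofuranyl ketal as in 14]-2-[(4,4,5,5-tetramethyl-1,3,2-dioxaborolan-2-yl)methyl]pent-2-enoate (C8 cis to CO2Me), via vinylalane 15 (not isolated)
Conditions: i-Bu2AlH (1.2 equiv), HMPA (2.5 equiv), THF, −20 to 0 °C, 1 h; then ICH2Bpin (1.5 equiv), 0 °C to rt
Reagents that add atoms: 2-(iodomethyl)-4,4,5,5-tetramethyl-1,3,2-dioxaborolane ICB1OC(C)(C)C(C)(C)O1; diisobutylaluminium hydride CC(C)C[AlH]CC(C)C (its aluminium is carried only by 15)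
Why: Conjugate syn-hydroalumination of the ynoate places H on C7 and Al on C11, the vinylalane then forms a boron ate complex with ICH2Bpin whose 1,2-metallate shift (Matteson-type homologation) displaces iodide with retention of alkene geometry, and the HMPA-complexed hydride attacks only the strongly electrophilic ynoate so that angelate, methyl ester, ketal and acetal survive.

**Step 9**
Reactants: 16 allylboronate ketal
Product: 17 methyl (2Z,4R,6R,7Z,10S)-4-(angeloyloxy)-10-[(tert-butyldimethylsilyloxy)methyl]-6-hydroxy-6-methyl-9,12-dioxo-2-[(4,4,5,5-tetramethyl-1,3,2-dioxaborolan-2-yl)methyl]dodeca-2,7-dienoate (in equilibrium with its hemiketal)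
Conditions: PPTS (30 mol %), acetone/H2O 10:1 (0.02 M), 35 °C, 3 h
Reagents that add atoms: water O
Why: Mild acid-catalysed acetal and ketal hydrolysis frees the C6 aldehyde and the Z-γ-hydroxy enone while TBS ether, pinacol boronate and esters stay intact, the ester-deactivated allylboronate is too slow to react between molecules under these conditions, and no stereocentre is changed.

**Step 10**
Reactants: 17 aldehyde allylboronate
Product: 19 15-O-tert-butyldimethylsilyl ether of the target (4S,6R,7S,8R,10R), via boron alkoxide 18 (not isolated)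
Conditions: toluene (1 mM), 80 °C, 36 h; then PPTS (20 mol %), rt
Reagents that add atoms: none
Why: Proposed new method: a macrocyclising carbonyl allylboration in which the acrylate β-carbon C7 (homoenolate equivalent) attacks the C6 aldehyde through a closed chair transition state with the Z-enone/hemiketal turn holding the chain ends close, the fixed alkene geometry (C8 cis to CO2Me) places C5 and C8 both equatorial and gives the 6,7-anti adduct and hence the trans-lactone, A(1,3) strain against CO2Me keeps H8 in the alkene plane so that the aldehyde adds anti to the bulky C9 branch and 8R sets 7S and 6R, and the boron alkoxide then closes the lactone on the methyl ester; the closest known reaction types are the intermolecular 2-alkoxycarbonylallylboration–lactonisation of aldehydes and the macrocyclic Barbier allylations that close germacranolide rings.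

**Step 11**
Reactants: 19 TBS ether
Product: 20 target CNP0219400.1
Conditions: HF·pyridine, pyridine, THF, 0 °C
Reagents that add atoms: none
Why: Fluoride-mediated desilylation under buffered, weakly acidic conditions removes the primary TBS group without β-elimination or C4 epimerisation of the β-hydroxy ketone and without addition to the methylene lactone, so all five stereocentres and both Z alkenes are kept.

**Compound list**
1 | allyloxy(tert-butyl)dimethylsilane | C=CCO[Si](C)(C)C(C)(C)C | starting material
2 | (E)-crotonaldehyde | C/C=C/C=O | starting material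
3 | (E)-4-(tert-butyldimethylsilyloxy)but-2-enal | O=C/C=C/CO[Si](C)(C)C(C)(C)C | intermediate
4 | 2-methylfuran | Cc1ccco1 | starting material
5 | (S)-4-(tert-butyldimethylsilyloxy)-3-(5-methylfuran-2-yl)butanal (not isolated) | O=CC[C@@H](CO[Si](C)(C)C(C)(C)C)c1ccc(C)o1 | intermediate
6 | (S)-tert-butyl[4,4-dimethoxy-2-(5-methylfuran-2-yl)butoxy]dimethylsilane | COC(OC)C[C@@H](CO[Si](C)(C)C(C)(C)C)c1ccc(C)o1 | intermediate
7 | (S,Z)-6-[(tert-butyldimethylsilyloxy)methyl]-8,8-dimethoxyoct-3-ene-2,5-dione | COC(OC)C[C@@H](CO[Si](C)(C)C(C)(C)C)C(=O)/C=C\C(C)=O | intermediate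
8 | (3S,5Z,7R)-3-[(tert-butyldimethylsilyloxy)methyl]-7-hydroxy-1,1-dimethoxy-7-methyldeca-5,9-dien-4-one, open form of its hemiketal (not isolated) | COC(OC)C[C@@H](CO[Si](C)(C)C(C)(C)C)C(=O)/C=C\[C@](C)(O)CC=C | intermediate
9 | (5R)-5-allyl-2-methoxy-5-methyl-2,5-dihydrofuran carrying the (2S)-1-(TBSO)-4,4-dimethoxybutan-2-yl group at C2, anomer mixture | COC(OC)C[C@@H](CO[Si](C)(C)C(C)(C)C)C1(OC)C=C[C@@](C)(CC=C)O1 | intermediate
10 | C8 aldehyde, (2R)-dihydrofuran-2-ylacetaldehyde | COC(OC)C[C@@H](CO[Si](C)(C)C(C)(C)C)C1(OC)C=C[C@@](C)(CC=O)O1 | intermediate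
11 | methyl propiolate | C#CC(=O)OC | starting material
12 | (8S)-γ-hydroxy ynoate | COC(OC)C[C@@H](CO[Si](C)(C)C(C)(C)C)C1(OC)C=C[C@@](C)(C[C@H](O)C#CC(=O)OC)O1 | intermediate
13 | angelic acid, (Z)-2-methylbut-2-enoic acid | OC(=O)/C(C)=C\C | starting material
14 | (8R)-γ-angeloyloxy ynoate | COC(OC)C[C@@H](CO[Si](C)(C)C(C)(C)C)C1(OC)C=C[C@@](C)(C[C@@H](OC(=O)/C(C)=C\C)C#CC(=O)OC)O1 | intermediate
15 | α-(diisobutylaluminio) enoate, C8 cis to CO2Me (not isolated) | COC(OC)C[C@@H](CO[Si](C)(C)C(C)(C)C)C1(OC)C=C[C@@](C)(C[C@@H](OC(=O)/C(C)=C\C)/C=C(\C(=O)OC)[Al](CC(C)C)CC(C)C)O1 | intermediate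
16 | (Z)-2-(methoxycarbonyl)allylboronate ketal | COC(OC)C[C@@H](CO[Si](C)(C)C(C)(C)C)C1(OC)C=C[C@@](C)(C[C@@H](OC(=O)/C(C)=C\C)/C=C(\C(=O)OC)CB2OC(C)(C)C(C)(C)O2)O1 | intermediate
17 | acyclic aldehyde allylboronate, open Z-γ-hydroxy enone form | O=CC[C@@H](CO[Si](C)(C)C(C)(C)C)C(=O)/C=C\[C@](C)(O)C[C@@H](OC(=O)/C(C)=C\C)/C=C(\C(=O)OC)CB1OC(C)(C)C(C)(C)O1 | intermediate
18 | ten-membered C6 boron alkoxide with acrylate side chain on C7 (not isolated) | C=C(C(=O)OC)[C@H]1[C@H](OB2OC(C)(C)C(C)(C)O2)C[C@@H](CO[Si](C)(C)C(C)(C)C)C(=O)/C=C\[C@](C)(O)C[C@H]1OC(=O)/C(C)=C\C | intermediate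
19 | 15-O-TBS ether of the target | C=C1C(=O)O[C@@H]2C[C@@H](CO[Si](C)(C)C(C)(C)C)C(=O)/C=C\[C@](C)(O)C[C@@H](OC(=O)/C(C)=C\C)[C@@H]12 | intermediate
20 | CNP0219400.1 (4S,6R,7S,8R,10R) | C=C1C(=O)O[C@@H]2C[C@@H](CO)C(=O)/C=C\[C@](C)(O)C[C@@H](OC(=O)/C(C)=C\C)[C@@H]12 | target

**Step count and risks**

Total step count: 11. Longest linear sequence: 11 (from 1).

The three steps most likely to fail are 10, 8 and 4.

Step 10 (ring closure). The deactivated boronate may oligomerise, or the aldehyde may stay locked up as a lactol or spiroketal. The fallback sets out from 14. The same hydroalumination is quenched with paraformaldehyde to give the 2-(hydroxymethyl)enoate F1. CBr4/PPh3 converts it into the allylic bromide F2. PPTS in wet acetone unmasks the bromo aldehyde F3. CrCl2 in THF/DMF at 1 mM then closes ring and lactone by a Nozaki–Hiyama-type macrocyclic allylation through an allylchromium species of trivalent chromium. The route is rejoined at 19.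

Step 8 (allylboronate). The vinylalane may lose its geometry through the allenolate, or the hydride may touch the angelate. The fallback sets out from 14. Bu3SnH with Pd(PPh3)4 adds syn to give the α-stannyl enoate F4. Iodine gives the α-iodo enoate F5 with retention. A Negishi coupling with IZnCH2Bpin (from ICH2Bpin and zinc dust) under Pd(PPh3)4 delivers the boronate by stereospecific cross-coupling instead of a metallate shift. The route is rejoined at 16.

Step 4 (C10). The Z-ene-dione may isomerise, or it may react with low facial selectivity. The fallback sets out from 7 and gives up catalyst control. A Barbier allylation with allyl bromide and indium in THF/H2O, followed by MeOH/PPTS, gives both C10 epimers. Because C4 is already set, these are diastereomers, so 9 is separated by chromatography from the C10-epimeric ketal F6. The route is rejoined at 9.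

**Further compounds**
F1 | step 10 | 2-(hydroxymethyl)enoate ketal, C8 cis to CO2Me | COC(OC)C[C@@H](CO[Si](C)(C)C(C)(C)C)C1(OC)C=C[C@@](C)(C[C@@H](OC(=O)/C(C)=C\C)/C=C(\C(=O)OC)CO)O1
F2 | step 10 | 2-(bromomethyl)enoate ketal, C8 cis to CO2Me | COC(OC)C[C@@H](CO[Si](C)(C)C(C)(C)C)C1(OC)C=C[C@@](C)(C[C@@H](OC(=O)/C(C)=C\C)/C=C(\C(=O)OC)CBr)O1
F3 | step 10 | acyclic bromo aldehyde, open Z-γ-hydroxy enone form | O=CC[C@@H](CO[Si](C)(C)C(C)(C)C)C(=O)/C=C\[C@](C)(O)C[C@@H](OC(=O)/C(C)=C\C)/C=C(\C(=O)OC)CBr
F4 | step 8 | α-(tributylstannyl) enoate ketal, C8 cis to CO2Me | COC(OC)C[C@@H](CO[Si](C)(C)C(C)(C)C)C1(OC)C=C[C@@](C)(C[C@@H](OC(=O)/C(C)=C\C)/C=C(\C(=O)OC)[Sn](CCCC)(CCCC)CCCC)O1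
F5 | step 8 | α-iodo enoate ketal, C8 cis to CO2Me | COC(OC)C[C@@H](CO[Si](C)(C)C(C)(C)C)C1(OC)C=C[C@@](C)(C[C@@H](OC(=O)/C(C)=C\C)/C=C(\C(=O)OC)I)O1
F6 | step 4 | C10 epimer of ketal 9 | COC(OC)C[C@@H](CO[Si](C)(C)C(C)(C)C)C1(OC)C=C[C@](C)(CC=C)O1
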